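**Retrosynthetic overview**
- The tertiary allylic hydroperoxide is made last, by a singlet-oxygen ene reaction (C–O bond) on a prenyl ketone side chain.
- The prenyl ketone comes from an α-methylene aldehyde plus prenyl bromide (the only C–C bond formed), followed by oxidation.
- The aldehyde oxygen and the epoxide come from one operation: an allylic hydroperoxide on the isopropenyl group hands one oxygen to the ring enone on its own face, giving the epoxide cis to the side chain (key C–O step).
- The ester C–O bond is set first, by trans-selective α′-oxygenation and acylation of (R)-(−)-carvone.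
- Ring order: the cyclohexane ring is taken intact from carvone (it supplies the side-chain-bearing stereocentre); the oxirane is the only ring formed (step 2).

Assumption: the SMILES is read as drawn, i.e. epoxide oxygen cis and ester oxygen trans to the side chain, (1S,3S,4S,6S); locants follow carvone numbering (C1 carbonyl, C2 methyl-bearing, C5 side-chain-bearing, C6 ester-bearing; side chain C8 attached to C5, C9 exocyclic CH2, C10 the former methyl, then C11–C13).

**Step 1**
Reactants: 1 (R)-(−)-carvone; 2 3-methylbutanoyl chloride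
Product: 5 (1S,6S)-3-methyl-2-oxo-6-(prop-1-en-2-yl)cyclohex-3-en-1-yl 3-methylbutanoate, via sodium dienolate 3 (not isolated), via sodium alkoxide 4 (not isolated)
Conditions: NaN(SiMe3)2 (1.05 equiv), THF, −78 °C; 2-(phenylsulfonyl)-3-phenyloxaziridine (1.2 equiv), −78 °C; then 2 (1.5 equiv), −78 → 0 °C
Reagents that add atoms: 2-(phenylsulfonyl)-3-phenyloxaziridine (Davis oxaziridine), O=S(=O)(c1ccccc1)N1OC1c1ccccc1
Why: Kinetic α′-deprotonation at C6 followed by Davis enolate oxidation puts the oxygen on the face anti to the adjacent C5 isopropenyl group, which sets the new C6 stereocentre trans (S), and the alkoxide is O-acylated in the same flask.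

**Step 2**
Reactants: 5 (1S,6S)-3-methyl-2-oxo-6-(prop-1-en-2-yl)cyclohex-3-en-1-yl 3-methylbutanoate
Product: 7 (1S,3S,4S,6S)-4-(3-hydroxyprop-1-en-2-yl)-1-methyl-2-oxo-7-oxabicyclo[4.1.0]heptan-3-yl 3-methylbutanoate, via allylic hydroperoxide 6 (not isolated)
Conditions: O2, 5,10,15,20-tetraphenylporphyrin (1 mol%), white LEDs, CH2Cl2, 0 °C; then dilute to 5 mM with toluene, DBU (0.2 equiv), 0 °C → rt
Reagents that add atoms: dioxygen (used as singlet oxygen), O=O
Why: Proposed new method: a Schenck ene reaction at the only electron-rich alkene (the isopropenyl group; the enone C=C is inert to singlet oxygen) gives primary allylic hydroperoxide 6; its DBU-generated peroxy anion is tied to C5 and can reach the enone β-carbon C3 only on the side-chain face, through a seven-membered, chair-like axial peroxy-Michael addition across the 1,3-diaxial positions; the resulting enolate then closes on the proximal peroxide oxygen and expels the C10 alkoxide, so both epoxide C–O bonds and the C2 and C3 stereocentres are set cis to the side chain, the reverse of the trans outcome of intermolecular alkaline H2O2, while high dilution suppresses intermolecular transfer; the closest known reactions are Weitz–Scheffer epoxidation of enones with alkyl hydroperoxides and base, and intramolecular peroxy-Michael additions that give cyclic peroxides.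

**Step 3**
Reactants: 7 (1S,3S,4S,6S)-4-(3-hydroxyprop-1-en-2-yl)-1-methyl-2-oxo-7-oxabicyclo[4.1.0]heptan-3-yl 3-methylbutanoate
Product: 8 (1S,3S,4S,6S)-1-methyl-2-oxo-4-(3-oxoprop-1-en-2-yl)-7-oxabicyclo[4.1.0]heptan-3-yl 3-methylbutanoate
Conditions: Dess–Martin periodinane, NaHCO3, CH2Cl2, 0 °C → rt
Reagents that add atoms: none
Why: Dess–Martin oxidation of a primary allylic alcohol to the enal is mild and neutral, leaving the epoxy ketone and the ester untouched, and no stereocentre is affected.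

**Step 4**
Reactants: 8 (1S,3S,4S,6S)-1-methyl-2-oxo-4-(3-oxoprop-1-en-2-yl)-7-oxabicyclo[4.1.0]heptan-3-yl 3-methylbutanoate; 9 1-bromo-3-methylbut-2-ene (prenyl bromide)
Product: 11 (1S,3S,4S,6S)-4-(3-hydroxy-6-methylhepta-1,5-dien-2-yl)-1-methyl-2-oxo-7-oxabicyclo[4.1.0]heptan-3-yl 3-methylbutanoate, via branched homoallylic alcohol 10 (not isolated)
Conditions: In powder (1.5 equiv), H2O (6 equiv), CH2Cl2 (concentrated), rt, 48 h
Reagents that add atoms: none
Why: An indium Barbier prenylation is selective for the aldehyde over the hindered ketone and the ester, and under concentrated, water-limited conditions the kinetic γ-adduct 10 is converted by the trivalent indium Lewis acid (retro-allylation and 2-oxonia-Cope shift) into the linear α-adduct; the new carbinol centre forms as an epimer mixture that is erased in step 5.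

**Step 5**
Reactants: 11 (1S,3S,4S,6S)-4-(3-hydroxy-6-methylhepta-1,5-dien-2-yl)-1-methyl-2-oxo-7-oxabicyclo[4.1.0]heptan-3-yl 3-methylbutanoate
Product: 12 (1S,3S,4S,6S)-1-methyl-4-(6-methyl-3-oxohepta-1,5-dien-2-yl)-2-oxo-7-oxabicyclo[4.1.0]heptan-3-yl 3-methylbutanoate
Conditions: Dess–Martin periodinane, NaHCO3, CH2Cl2, 0 °C
Reagents that add atoms: none
Why: Buffered Dess–Martin oxidation gives the β,γ-unsaturated ketone without acid or base that would move the prenyl double bond into conjugation.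

**Step 6**
Reactants: 12 (1S,3S,4S,6S)-1-methyl-4-(6-methyl-3-oxohepta-1,5-dien-2-yl)-2-oxo-7-oxabicyclo[4.1.0]heptan-3-yl 3-methylbutanoate
Product: 13 (1S,3S,4S,6S)-4-[(4E)-6-hydroperoxy-6-methyl-3-oxohepta-1,4-dien-2-yl]-1-methyl-2-oxo-7-oxabicyclo[4.1.0]heptan-3-yl 3-methylbutanoate
Conditions: O2, 5,10,15,20-tetraphenylporphyrin (1 mol%), white LEDs, CH2Cl2, −20 °C
Reagents that add atoms: dioxygen (used as singlet oxygen), O=O
Why: In this Schenck ene reaction singlet oxygen attacks only the trisubstituted prenyl alkene (the α-methylene ketone is electron-poor); abstraction of a C11 hydrogen, which is allylic and α to the ketone, moves the double bond into conjugation with E geometry and places the hydroperoxide on the tertiary carbon, with the secondary hydroperoxide regioisomer expected as the minor product to be removed by chromatography; no stereocentre is formed.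

**Compound list**
1 | (R)-(−)-carvone, (5R)-2-methyl-5-(prop-1-en-2-yl)cyclohex-2-en-1-one | CC(=C)[C@@H]1CC=C(C)C(=O)C1 | starting material
2 | 3-methylbutanoyl chloride (isovaleryl chloride) | CC(C)CC(=O)Cl | starting material
3 | sodium (3R)-6-methyl-3-(prop-1-en-2-yl)cyclohexa-1,5-dien-1-olate (cross-conjugated C1–C6 enolate of 1) | C=C(C)[C@@H]1CC=C(C)C([O-])=C1.[Na+] | intermediate
4 | sodium (1S,6S)-3-methyl-2-oxo-6-(prop-1-en-2-yl)cyclohex-3-en-1-olate (alkoxide oxygen trans to isopropenyl) | C=C(C)[C@@H]1CC=C(C)C(=O)[C@H]1[O-].[Na+] | intermediate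
5 | (1S,6S)-3-methyl-2-oxo-6-(prop-1-en-2-yl)cyclohex-3-en-1-yl 3-methylbutanoate (ester oxygen trans to isopropenyl) | C=C(C)[C@@H]1CC=C(C)C(=O)[C@H]1OC(=O)CC(C)C | intermediate
6 | (1S,6S)-6-(3-hydroperoxyprop-1-en-2-yl)-3-methyl-2-oxocyclohex-3-en-1-yl 3-methylbutanoate | C=C(COO)[C@@H]1CC=C(C)C(=O)[C@H]1OC(=O)CC(C)C | intermediate
7 | (1S,3S,4S,6S)-4-(3-hydroxyprop-1-en-2-yl)-1-methyl-2-oxo-7-oxabicyclo[4.1.0]heptan-3-yl 3-methylbutanoate (epoxide cis to side chain, ester trans) | C=C(CO)[C@@H]1C[C@@H]2O[C@]2(C)C(=O)[C@H]1OC(=O)CC(C)C | intermediate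
8 | (1S,3S,4S,6S)-1-methyl-2-oxo-4-(3-oxoprop-1-en-2-yl)-7-oxabicyclo[4.1.0]heptan-3-yl 3-methylbutanoate | C=C(C=O)[C@@H]1C[C@@H]2O[C@]2(C)C(=O)[C@H]1OC(=O)CC(C)C | intermediate
9 | 1-bromo-3-methylbut-2-ene (prenyl bromide) | CC(C)=CCBr | starting material
10 | (1S,3S,4S,6S)-4-(3-hydroxy-4,4-dimethylhexa-1,5-dien-2-yl)-1-methyl-2-oxo-7-oxabicyclo[4.1.0]heptan-3-yl 3-methylbutanoate (γ-adduct, carbinol epimers) | C=C(C(O)C(C)(C)C=C)[C@@H]1C[C@@H]2O[C@]2(C)C(=O)[C@H]1OC(=O)CC(C)C | intermediate
11 | (1S,3S,4S,6S)-4-(3-hydroxy-6-methylhepta-1,5-dien-2-yl)-1-methyl-2-oxo-7-oxabicyclo[4.1.0]heptan-3-yl 3-methylbutanoate (carbinol epimers) | C=C(C(O)CC=C(C)C)[C@@H]1C[C@@H]2O[C@]2(C)C(=O)[C@H]1OC(=O)CC(C)C | intermediate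
12 | (1S,3S,4S,6S)-1-methyl-4-(6-methyl-3-oxohepta-1,5-dien-2-yl)-2-oxo-7-oxabicyclo[4.1.0]heptan-3-yl 3-methylbutanoate | C=C(C(=O)CC=C(C)C)[C@@H]1C[C@@H]2O[C@]2(C)C(=O)[C@H]1OC(=O)CC(C)C | intermediate
13 | (1S,3S,4S,6S)-4-[(4E)-6-hydroperoxy-6-methyl-3-oxohepta-1,4-dien-2-yl]-1-methyl-2-oxo-7-oxabicyclo[4.1.0]heptan-3-yl 3-methylbutanoate (CNP0241468.1) | C=C(C(=O)/C=C/C(C)(C)OO)[C@@H]1C[C@@H]2O[C@]2(C)C(=O)[C@H]1OC(=O)CC(C)C | target

**Totals**
Total step count: 6. Longest linear sequence: 6 steps (1 → 13).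

**Steps most likely to fail, with fallbacks**

Step 2 (the proposed new step). The ene reaction of a 1,1-disubstituted alkene with singlet oxygen is slow, and the tethered oxygen transfer may lose to intermolecular transfer, which would give the trans epoxide. Fallback by known chemistry, setting out from 5 and coming back at 7:
- Luche reduction (NaBH4, CeCl3·7H2O, MeOH, −78 °C) gives, by axial hydride delivery, the all-equatorial allylic alcohol (1S,2S,6S)-2-hydroxy-3-methyl-6-(prop-1-en-2-yl)cyclohex-3-en-1-yl 3-methylbutanoate F1.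
- Hydroxyl-directed epoxidation (VO(acac)2 cat., t-BuOOH, CH2Cl2) places the oxygen on the hydroxyl face, which is the side-chain face, and gives epoxy alcohol (1R,2R,3S,4S,6S)-2-hydroxy-1-methyl-4-(prop-1-en-2-yl)-7-oxabicyclo[4.1.0]heptan-3-yl 3-methylbutanoate F2.
- Dess–Martin oxidation gives epoxy ketone (1S,3S,4S,6S)-1-methyl-2-oxo-4-(prop-1-en-2-yl)-7-oxabicyclo[4.1.0]heptan-3-yl 3-methylbutanoate F3.
- Allylic hydroxylation of the isopropenyl methyl group (SeO2 cat., t-BuOOH, CH2Cl2) then gives 7.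

Step 4. The γ-to-α equilibration may stall at branched alcohol 10, or the indium Lewis acid may damage the epoxy ketone over 48 h. Fallback, setting out from 8 and coming back at 11: a short indium Barbier allylation with allyl bromide (In, THF/H2O, rt), which has no regiochemical ambiguity, gives homoallylic alcohol (1S,3S,4S,6S)-4-(3-hydroxyhexa-1,5-dien-2-yl)-1-methyl-2-oxo-7-oxabicyclo[4.1.0]heptan-3-yl 3-methylbutanoate F4. Cross-metathesis of its terminal alkene with 2-methyl-2-butene (second-generation Grubbs catalyst RuCl2(=CHPh)(PCy3)(H2IMes), 40 °C) then gives 11; the 1,1-disubstituted alkene does not take part.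

Step 6. The ratio of tertiary to secondary hydroperoxide may be poor. Fallback with a regiospecific ionic sequence, setting out from 12 and coming back at 13: Markovnikov bromo-hydroperoxidation of the prenyl alkene (1,3-dibromo-5,5-dimethylhydantoin, ethereal anhydrous H2O2, −40 °C) opens the bromonium ion at the tertiary carbon and gives (1S,3S,4S,6S)-4-(5-bromo-6-hydroperoxy-6-methyl-3-oxohept-1-en-2-yl)-1-methyl-2-oxo-7-oxabicyclo[4.1.0]heptan-3-yl 3-methylbutanoate F5. Its bromide is β to the ketone, so brief treatment with Et3N (1 equiv, CH2Cl2, −20 °C) eliminates HBr by an E1cB path and gives the E enone 13.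

**Further compounds**
F1 | step 2 | (1S,2S,6S)-2-hydroxy-3-methyl-6-(prop-1-en-2-yl)cyclohex-3-en-1-yl 3-methylbutanoate | C=C(C)[C@@H]1CC=C(C)[C@H](O)[C@H]1OC(=O)CC(C)C
F2 | step 2 | (1R,2R,3S,4S,6S)-2-hydroxy-1-methyl-4-(prop-1-en-2-yl)-7-oxabicyclo[4.1.0]heptan-3-yl 3-methylbutanoate | C=C(C)[C@@H]1C[C@@H]2O[C@]2(C)[C@H](O)[C@H]1OC(=O)CC(C)C
F3 | step 2 | (1S,3S,4S,6S)-1-methyl-2-oxo-4-(prop-1-en-2-yl)-7-oxabicyclo[4.1.0]heptan-3-yl 3-methylbutanoate | C=C(C)[C@@H]1C[C@@H]2O[C@]2(C)C(=O)[C@H]1OC(=O)CC(C)C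
F4 | step 4 | (1S,3S,4S,6S)-4-(3-hydroxyhexa-1,5-dien-2-yl)-1-methyl-2-oxo-7-oxabicyclo[4.1.0]heptan-3-yl 3-methylbutanoate | C=C(C(O)CC=C)[C@@H]1C[C@@H]2O[C@]2(C)C(=O)[C@H]1OC(=O)CC(C)C
F5 | step 6 | (1S,3S,4S,6S)-4-(5-bromo-6-hydroperoxy-6-methyl-3-oxohept-1-en-2-yl)-1-methyl-2-oxo-7-oxabicyclo[4.1.0]heptan-3-yl 3-methylbutanoate | C=C(C(=O)CC(Br)C(C)(C)OO)[C@@H]1C[C@@H]2O[C@]2(C)C(=O)[C@H]1OC(=O)CC(C)C
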